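The earlier runs and the new flask were computed with constants of no real substance; the scatter is artificial.

The constants stayed hidden from me, so I reckoned from the charge and the readings.

| flask | electrophile | free base | protonated nucleophile | protic impurity | remark | time |
|---|---|---|---|---|---|---|
| Monday's | 0.020 M | 0.024 M | 0.050 M | 6 mM | run made earlier |  |
| Wednesday's | 0.020 M | 0.024 M | 0.034 M | 6 mM | run made earlier |  |
| Saturday's | 0.020 M | 0.024 M | 0.075 M | 6 mM | run made earlier |  |
| delta | 0.020 M | 0.0240 M | 0.0500 M | 6.00 mM | everything together in a closed stirred flask, run for 20 min | 20 min |
| alpha | 0.020 M (fed, over 10.0 min) | 0.0240 M | 0.0500 M | 6.00 mM | a stirred flask in which electrophile is dosed at a steady rate over 10.0 min without added volume, worked up at 20 min | 20 min |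
| gamma | 0.020 M | 0.0240 M | 0.0500 M | 6.00 mM | a single well-mixed tank run continuously and read at steady state, 20 min in it on average |  |
| epsilon | 0.020 M | 0.0240 M | 0.0500 M | 6.00 mM | one stirred flow tank at steady state, fed with the mixture as stated, mean residence time 100 min |  |

- Monday's (time / min: target / %): 1.50: 11; 4.00: 21; 8.00: 32; 20.0: 49
- Wednesday's (time / min: target / %): 3.00: 19; 6.00: 28; 10.0: 38; 12.0: 39
- Saturday's (time / min: target / %): 1.50: 11; 4.00: 23; 8.00: 32; 12.0: 41

(standard deviation of a reading: 1.5 percentage points)

- the stated concentrations are those of everything mixed, before any reaction; amounts are the same in each set-up
- reactions considered so far: acid set free -> by-product carried off; acid set free + target -> side product; acid set free + free base <-> salt of the base; protic impurity + free base -> quenched reagent; nucleophile + acid set free <-> protonated nucleophile; electrophile + nucleophile -> acid set free + target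
- the feed brings no volume worth counting
- the earlier runs were made in a closed, stirred flask

1. order of the set-ups by the amount of target at the outlet or at the end, in percent of the electrophile put in, highest first (delta / alpha / gamma / epsilon)
2. amount of target at the outlet or at the end, in percent of the electrophile put in, delta
3. amount of target at the outlet or at the end, in percent of the electrophile put in, alpha
4. amount of target at the outlet or at the end, in percent of the electrophile put in, gamma
5. amount of target at the outlet or at the end, in percent of the electrophile put in, epsilon

At 12.0 min, Wednesday's run gave 39% and Saturday's 41%, a gap of 2 percentage points against a scatter of 1.5 points per reading, though c(protonated nucleophile) differed by a factor of 2.21. I therefore took the free base as the supplier of nucleophile and counted it as a budget. If the protic impurity took its whole 6.00 mM, 18.0 mM of free base remained. Each target uses one nucleophile and sets free one acid, so it costs two base equivalents. That pays for 9.00 mM of target, less than the 20 mM of electrophile, which makes the free base the limiting reagent. I called the resulting yield, reached with no acid carried off, the no-loss ceiling: 45.0% of the electrophile charged.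

I then turned the question round. For the target to stop at that ceiling, Monday's last reading had to stand at or under it, but it stood at 49%, which is 4 points above. So at least one of the ceiling's two assumptions failed in Monday's flask: that the protic impurity took its whole 6.00 mM, or that no acid was carried off. The readings did not tell me which. With no free base lost to the protic impurity, the same count gave 60.0%. I placed epsilon highest, because its 100 min mean residence time is longer than delta's 20 min. I placed alpha below delta, because its electrophile spends 15.0 min in the flask on average, less than 20 min.

The forecast gave epsilon > delta > alpha > gamma, with 49% for delta, 43% for alpha, 34% for gamma and 58% for epsilon, holding that “slow acid removal must regenerate nucleophile late on”.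

The flasks gave epsilon > delta > alpha > gamma: delta 48.5%, alpha 43.4%, gamma 36.6%, epsilon 52.7%, the last 5.3 points under the forecast.

    acid set free → by-product carried off (k = 6.40 × 10⁻⁴ /s)
    acid set free + target → side product (k = 0.00780 /M/s)
    acid set free + free base ⇌ salt of the base, settled at all times (K = 2.70 × 10⁵ /M)
    protic impurity + free base → quenched reagent (k = 0.0760 /M/s)
    nucleophile + acid set free ⇌ protonated nucleophile, settled at all times (K = 34000 /M)
    electrophile + nucleophile → acid set free + target (k = 0.0570 /M/s)

Delta still held 51.4% of its electrophile at the end. Delta stood 3.5 points above the ceiling, which at two base equivalents per target is 1.40 mM of base beyond the budget. Epsilon stood 7.7 points above it, or 3.08 mM beyond the budget.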